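**Retrosynthetic overview**
1. Numbering as in spiro[5.5]undecane: ring B = C1–C6, ring A = C6–C11, spiro carbon C6; the target is (2R,3R,6R,10S). Enabling feature: C7, the sp2 carbon of ring A next to C6, can be a ketone, so C6 can be the α-carbon of a β-keto ester. The C5–C6 bond of ring B is the axial bond on ring A, trans to Br at C10.
2. C3–Br and C2–Cl ⇐ chlorohydrin ⇐ C2=C3 alkene; C7=CH2 ⇐ C7 ketone (spiro ketone 13).
3. Ring B of 13 ⇐ eight-membered β-keto lactone 10 (ring C6–C(=O)–O–C5–C4–C3–C2–C1). Iodide opens O–C5, CO2 leaves, and the C6 enolate closes C6–C5; the contraction from eight to six atoms sets C6.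
4. 10 ⇐ ring-closing metathesis of an allyl arm (C1–C2) and a 3-methylbut-3-enyl ester arm (C3–C5) on a ring A β-keto ester. Ring A ⇐ bromonium cyclisation (C6–C11 bond) of (S)-bromochloride 7, which comes from an enantioselective bromolactonisation of 1.
5. Ring order: δ-lactone 2 (temporary) → ring A → eight-membered lactone (temporary) → ring B.

Key step: step 7

Step 1
Reactants: 1 5-methylhex-4-enoic acid
Product: 2 (5S)-5-bromo-6,6-dimethyloxan-2-one
Conditions: NBS, cinchona-derived amino-thiocarbamate catalyst (10 mol %), CHCl3–toluene, −60 °C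
Reagents that add atoms: N-bromosuccinimide, O=C1CCC(=O)N1Br
Why: Catalytic enantioselective bromolactonisation: the chiral Lewis-base–bromenium complex picks one alkene face and the carboxyl group opens the bromonium ion at its tertiary carbon (6-endo, Markovnikov), so the single stereocentre, the C–Br carbon that becomes C10, is set by the catalyst, whose pseudo-enantiomer is chosen to give S.

Step 2
Reactants: 2 (5S)-5-bromo-6,6-dimethyloxan-2-one
Product: 3 (4S)-4-bromo-5-chloro-5-methylhexanoyl chloride
Conditions: SOCl2, ZnCl2 (5 mol %), toluene, 55 °C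
Reagents that add atoms: thionyl chloride, O=S(Cl)Cl
Why: Lewis-acid-catalysed chlorinative opening of a lactone with thionyl chloride (the route from lactones to ω-chloroacyl chlorides): the tertiary C–O bond ionises with help from the neighbouring bromine and chloride returns to the tertiary carbon, so the C–Br stereocentre is not touched.

Step 3
Reactants: 3 (4S)-4-bromo-5-chloro-5-methylhexanoyl chloride; 4 Meldrum's acid (2,2-dimethyl-1,3-dioxane-4,6-dione); 5 3-methylbut-3-en-1-ol
Product: 7 3-methylbut-3-en-1-yl (6S)-6-bromo-7-chloro-7-methyl-3-oxooctanoate, via acyl Meldrum's acid 6 (not isolated)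
Conditions: 4, pyridine, CH2Cl2, 0 °C; then 5, toluene, 85 °C
Reagents that add atoms: none
Why: Meldrum's acid route to β-keto esters: C-acylation gives 6, which on heating loses acetone and CO2 to an acylketene that alcohol 5 traps, under conditions too mild to ionise the tertiary chloride; no stereocentre is formed.

Step 4
Reactants: 7 3-methylbut-3-en-1-yl (6S)-6-bromo-7-chloro-7-methyl-3-oxooctanoate
Product: 8 3-methylbut-3-en-1-yl (3S)-3-bromo-2,2-dimethyl-6-oxocyclohexane-1-carboxylate (ester-bearing carbon epimerisable)
Conditions: (CF3)2CHOH (0.02 M), 2,6-di-tert-butyl-4-methylpyridine, 35 °C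
Reagents that add atoms: none
Why: Stereospecific solvolytic bromonium cyclisation (cation–olefin type, 6-endo at the enol): the ionising solvent removes the tertiary chloride with anchimeric help from bromine, the enol carbon of the β-keto ester attacks the tertiary end of the enantiopure bromonium ion through a chair with bromine equatorial, C10 keeps its configuration, and the new ester-bearing carbon is epimerisable and without consequence.

Step 5
Reactants: 8 3-methylbut-3-en-1-yl (3S)-3-bromo-2,2-dimethyl-6-oxocyclohexane-1-carboxylate
Product: 9 3-methylbut-3-en-1-yl (3S)-3-bromo-2,2-dimethyl-6-oxo-1-(prop-2-en-1-yl)cyclohexane-1-carboxylate (either configuration at the new quaternary carbon serves)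
Conditions: allyl methyl carbonate, Pd(PPh3)4 (5 mol %), THF, 40 °C
Reagents that add atoms: allyl methyl carbonate, C=CCOC(=O)OC
Why: Tsuji–Trost allylation with zerovalent palladium under neutral conditions: the soft β-keto ester carbon attacks the π-allyl complex, the alkyl bromide and the homoallylic ester are inert, and the configuration of the new quaternary carbon is irrelevant because step 7 erases it.

Step 6
Reactants: 9 3-methylbut-3-en-1-yl (3S)-3-bromo-2,2-dimethyl-6-oxo-1-(prop-2-en-1-yl)cyclohexane-1-carboxylate
Product: 10 (4S,11Z)-4-bromo-5,5,11-trimethyl-8-oxaspiro[5.7]tridec-11-ene-1,7-dione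
Conditions: second-generation Grubbs catalyst RuCl2(=CHPh)(PCy3)(H2IMes) (10 mol %), toluene (1 mM), 90 °C, slow addition, argon sparge
Reagents that add atoms: none
Why: Ring-closing metathesis: the monosubstituted allyl alkene loads the ruthenium carbene, which closes onto the 1,1-disubstituted alkene with loss of ethene, the geminal substitution at C6 and high dilution favouring the eight-membered ring, whose size allows only the Z alkene.

Step 7
Reactants: 10 (4S,11Z)-4-bromo-5,5,11-trimethyl-8-oxaspiro[5.7]tridec-11-ene-1,7-dione
Product: 13 (6S,10S)-10-bromo-3,11,11-trimethylspiro[5.5]undec-2-en-7-one, via lithium iodo carboxylate 11 (not isolated), via lithium iodo enolate 12 (not isolated)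
Conditions: LiI (1 equiv), dry DMPU (5 mM), 4 Å sieves, 130 °C, argon
Reagents that add atoms: none
Why: Proposed new method: iodide opens the strained eight-membered lactone by SN2 attack at the unhindered O–CH2 carbon (C5), the β-keto carboxylate 11 loses CO2 to give regiospecifically the tetrasubstituted C6 enolate 12 that deprotonation could not reach, and 12 displaces its own primary iodide, so the ring C6–C(=O)–O–C5–C4–C3–C2–C1 shrinks by two atoms to ring B and LiI is returned. The closest known reaction type is the halide-induced decarboxylative ring contraction of α-acyl-γ-butyrolactones to acylcyclopropanes (Krapcho-type dealkylation followed by intramolecular enolate alkylation); new here are the ring sizes and the quaternary spiro carbon. Ring B closes in a 6-(enolexo)-exo-tet mode, helped by the Z alkene in the tether. The only new stereocentre, C6, is controlled by ring A: in the half-chair enolate with the C10 bromine equatorial, the pseudoaxial C11 methyl group blocks the face cis to bromine, so C5 enters axially on the face trans to bromine, which is the relative configuration of the target, while the configuration of C6 in 10 is erased. The step needs C- over O-alkylation, secured because O-attack would rebuild an eight-membered ring, and survival of the C10 bromide, secured by its equatorial neopentyl position (no SN2, no antiperiplanar hydrogen, wrong alignment for 1,3-elimination to a cyclopropane).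

Step 8
Reactants: 13 (6S,10S)-10-bromo-3,11,11-trimethylspiro[5.5]undec-2-en-7-one
Product: 14 (6R,10S)-10-bromo-3,11,11-trimethyl-7-methylidenespiro[5.5]undec-2-ene
Conditions: Ph3PCH3Br, KOtBu, toluene, 80 °C
Reagents that add atoms: methyltriphenylphosphonium bromide, C[P+](c1ccccc1)(c1ccccc1)c1ccccc1.[Br-]
Why: Wittig methylenation, a reaction that works on hindered spiro ketones of this kind: the small non-stabilised ylide reaches C7, enolisation towards C8 is reversible and harmless, and the equatorial neopentyl bromide has no antiperiplanar hydrogen for elimination; no stereocentre changes.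

Step 9
Reactants: 14 (6R,10S)-10-bromo-3,11,11-trimethyl-7-methylidenespiro[5.5]undec-2-ene
Product: 15 (2R,3R,6R,10S)-10-bromo-2-chloro-3,11,11-trimethyl-7-methylidenespiro[5.5]undecan-3-ol
Conditions: trichloroisocyanuric acid (0.35 equiv), acetone–H2O, 0 °C
Reagents that add atoms: trichloroisocyanuric acid, O=C1N(Cl)C(=O)N(Cl)C(=O)N1Cl; water, O
Why: Chlorohydrin formation (electrophilic chlorination in water): the trisubstituted C2=C3 alkene is more electron-rich and far less hindered than the neopentyl exocyclic methylene, C7 is pseudoaxial on ring B and its CH2 covers that face, so chlorine should add to C2 from the face of C11 and water should open the chloronium ion anti at the tertiary C3, which sets C2 and C3 trans and as in the target.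

Step 10
Reactants: 15 (2R,3R,6R,10S)-10-bromo-2-chloro-3,11,11-trimethyl-7-methylidenespiro[5.5]undecan-3-ol
Product: 16 (2R,3R,6R,10S)-3,10-dibromo-2-chloro-3,11,11-trimethyl-7-methylidenespiro[5.5]undecane
Conditions: 1-bromo-N,N,2-trimethylprop-1-en-1-amine, CH2Cl2, 0 °C to rt
Reagents that add atoms: 1-bromo-N,N,2-trimethylprop-1-en-1-amine, CC(C)=C(Br)N(C)C
Why: Neutral alcohol-to-bromide exchange with an α-bromoenamine (keteniminium activation, SN1 ion pair): the alkoxyiminium group leaves with help from the C2 chlorine, the same chloronium ion as in step 9 is formed and bromide opens it anti at C3, so the substitution should go with retention, while the absence of free acid spares the exocyclic alkene.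

**Compound list**
1 | 5-methylhex-4-enoic acid | CC(C)=CCCC(=O)O | starting material
2 | (5S)-5-bromo-6,6-dimethyloxan-2-one | O=C1CC[C@H](Br)C(C)(C)O1 | intermediate
3 | (4S)-4-bromo-5-chloro-5-methylhexanoyl chloride | ClC(=O)CC[C@H](Br)C(C)(C)Cl | intermediate
4 | Meldrum's acid | CC1(C)OC(=O)CC(=O)O1 | starting material
5 | 3-methylbut-3-en-1-ol | C=C(C)CCO | starting material
6 | 5-[(4S)-4-bromo-5-chloro-1-hydroxy-5-methylhexylidene]-2,2-dimethyl-1,3-dioxane-4,6-dione | CC1(C)OC(=O)C(=C(O)CC[C@H](Br)C(C)(C)Cl)C(=O)O1 | intermediate
7 | 3-methylbut-3-en-1-yl (6S)-6-bromo-7-chloro-7-methyl-3-oxooctanoate | C=C(C)CCOC(=O)CC(=O)CC[C@H](Br)C(C)(C)Cl | intermediate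
8 | 3-methylbut-3-en-1-yl (3S)-3-bromo-2,2-dimethyl-6-oxocyclohexane-1-carboxylate | C=C(C)CCOC(=O)C1C(=O)CC[C@H](Br)C1(C)C | intermediate
9 | 3-methylbut-3-en-1-yl (3S)-3-bromo-2,2-dimethyl-6-oxo-1-(prop-2-en-1-yl)cyclohexane-1-carboxylate | C=CCC1(C(=O)OCCC(C)=C)C(=O)CC[C@H](Br)C1(C)C | intermediate
10 | (4S,11Z)-4-bromo-5,5,11-trimethyl-8-oxaspiro[5.7]tridec-11-ene-1,7-dione | O=C1OCC/C(C)=C\CC12C(=O)CC[C@H](Br)C2(C)C | intermediate
11 | lithium (3S)-3-bromo-1-[(2Z)-5-iodo-3-methylpent-2-en-1-yl]-2,2-dimethyl-6-oxocyclohexane-1-carboxylate | [Li+].[O-]C(=O)C1(C/C=C(\CCI)C)C(=O)CC[C@H](Br)C1(C)C | intermediate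
12 | lithium (4S)-4-bromo-2-[(2Z)-5-iodo-3-methylpent-2-en-1-yl]-3,3-dimethylcyclohex-1-en-1-olate | [Li+].[O-]C1=C(C/C=C(\CCI)C)C(C)(C)[C@@H](Br)CC1 | intermediate
13 | (6S,10S)-10-bromo-3,11,11-trimethylspiro[5.5]undec-2-en-7-one | O=C1CC[C@H](Br)C(C)(C)[C@@]12CCC(C)=CC2 | intermediate
14 | (6R,10S)-10-bromo-3,11,11-trimethyl-7-methylidenespiro[5.5]undec-2-ene | C=C1CC[C@H](Br)C(C)(C)[C@@]12CCC(C)=CC2 | intermediate
15 | (2R,3R,6R,10S)-10-bromo-2-chloro-3,11,11-trimethyl-7-methylidenespiro[5.5]undecan-3-ol | C=C1CC[C@H](Br)C(C)(C)[C@@]12CC[C@@](C)(O)[C@H](Cl)C2 | intermediate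
16 | (2R,3R,6R,10S)-3,10-dibromo-2-chloro-3,11,11-trimethyl-7-methylidenespiro[5.5]undecane | C=C1CC[C@H](Br)C(C)(C)[C@@]12CC[C@@](C)(Br)[C@H](Cl)C2 | target

Total step count: 10. Longest linear sequence: 10.

**Steps most likely to fail**

Step 7. At 130 °C the enolate may be protonated before it closes the ring, the primary iodide may eliminate, or HBr may be lost from ring A.
- The fallback sets out from 10 and comes back at 13. It separates C–O cleavage from enolate generation, and each part is a known operation.
- Me3SiI in CH2Cl2 at room temperature cleaves the lactone at the O–CH2 bond (silyl iodide dealkylation of esters and lactones). This gives trimethylsilyl (3S)-3-bromo-1-[(2Z)-5-iodo-3-methylpent-2-en-1-yl]-2,2-dimethyl-6-oxocyclohexane-1-carboxylate F1.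
- CsF in dry DMF at 25–40 °C then removes the silyl group. The free β-keto carboxylate loses CO2 (fluoride-triggered decarboxylative enolate generation), and the enolate alkylates its own iodide on the same face to give 13.

Step 6. Oligomerisation may outrun closure of the eight-membered ring, and the carbene may engage the 1,1-disubstituted alkene too slowly.
- The fallback sets out from 8 and comes back at 10. It closes the ring at the C6–C1 bond instead of at the alkene.
- Cross metathesis of the ester alkene of 8 with (Z)-but-2-ene-1,4-diyl diacetate (second-generation Grubbs catalyst, CH2Cl2, reflux) gives 5-(acetyloxy)-3-methylpent-3-en-1-yl (3S)-3-bromo-2,2-dimethyl-6-oxocyclohexane-1-carboxylate F2.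
- NaH and Pd(PPh3)4 in THF at high dilution then bring about an intramolecular Tsuji–Trost alkylation, a reaction type known to close eight-membered lactones. C6 attacks the unsubstituted allyl terminus, and isomerisation of the π-allyl complex supplies the Z geometry of 10.

Step 10. The activated tertiary alcohol may lose a proton to give alkenes, bromide may enter from the wrong face, or the exocyclic alkene may take part in the ionisation.
- The fallback sets out from 13 and comes back at 16. It places both halogens before the methylene group.
- Trichloroisocyanuric acid in aqueous acetone converts 13, whose only alkene is C2=C3 and whose carbonyl oxygen lies on the C7 face, into (2R,3R,6S,10S)-10-bromo-2-chloro-3-hydroxy-3,11,11-trimethylspiro[5.5]undecan-7-one F3.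
- Me3SiBr in CH2Cl2 at 0 °C, where acid is harmless without the exocyclic alkene, gives (2R,3R,6S,10S)-3,10-dibromo-2-chloro-3,11,11-trimethylspiro[5.5]undecan-7-one F4.
- Non-basic methylenation with Cp2TiMe2 in toluene at 65 °C then gives 16.

**Further compounds**
F1 | step 7 | trimethylsilyl (3S)-3-bromo-1-[(2Z)-5-iodo-3-methylpent-2-en-1-yl]-2,2-dimethyl-6-oxocyclohexane-1-carboxylate | C[Si](C)(C)OC(=O)C1(C/C=C(\CCI)C)C(=O)CC[C@H](Br)C1(C)C
F2 | step 6 | 5-(acetyloxy)-3-methylpent-3-en-1-yl (3S)-3-bromo-2,2-dimethyl-6-oxocyclohexane-1-carboxylate | CC(=O)OCC=C(C)CCOC(=O)C1C(=O)CC[C@H](Br)C1(C)C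
F3 | step 10 | (2R,3R,6S,10S)-10-bromo-2-chloro-3-hydroxy-3,11,11-trimethylspiro[5.5]undecan-7-one | O=C1CC[C@H](Br)C(C)(C)[C@@]12CC[C@@](C)(O)[C@H](Cl)C2
F4 | step 10 | (2R,3R,6S,10S)-3,10-dibromo-2-chloro-3,11,11-trimethylspiro[5.5]undecan-7-one | O=C1CC[C@H](Br)C(C)(C)[C@@]12CC[C@@](C)(Br)[C@H](Cl)C2
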